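# Proposal: synthesis of epicatechin-(4β→6)-epicatechin-(4β→6)-epicatechin by two silicon-tethered pyran ring walks

## The problem

The target 22 is the B-type procyanidin trimer epicatechin-(4β→6)-epicatechin-(4β→6)-epicatechin: three flavan-3-ol units (top, middle, lower), each a benzene ring A fused to a pyran ring C that carries a catechol ring B on C2, joined by two bonds from C4 of one unit to C6 of ring A of the next. Of its eight stereocenters, the six at C2 and C3 (2R,3R in every unit) are those of (−)-epicatechin, and the two at C4 of the top and middle units are 3,4-trans, the arrangement that the C3 oxygen imposes on a nucleophile adding to a C4 cation, so stereochemistry can be bought and relayed. Regiochemistry cannot: flavan-4-yl cations attack ring A of a benzylated flavan-3-ol mainly at C8, between one benzyloxy group and the compact ring oxygen, and only to a minor extent at C6, which is hemmed in by two benzyloxy groups, so both junctions of 22 are of the disfavoured kind. The fifteen hydroxyl groups must stay masked to the end, because the free phenols are oxidized in air and base, the C4–aryl bonds are cleaved by acid, and C2 epimerizes in base once the ring B phenols are free; the last operations must therefore be close to neutral. The feature that offers a way round the C6 problem is the position of C4a in a chain-extending unit: it lies between C8a, which carries the pyran oxygen O1, and C5, which carries a phenolic oxygen. If the bond to C2 is moved from O1 to the C5 oxygen, ring C is re-formed on the other side of C4a, the ring is renumbered, and the carbon that holds the unit above changes from C8 to C6 without any C–C bond being touched. Two groups are placed to drive such a ring walk: the C3 oxygen of the unit above can reach O1 through a seven-membered ring, and the C3 oxygen of the walking unit is vicinal to C2 and can assist its ionization and return its configuration.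

## Retrosynthesis

**Unmasking (22 ⇐ 21 ⇐ 20 ⇐ 19).** The last bonds cut are ten O–benzyl bonds (21), the four Si–O bonds of two di-tert-butylsilylenes (20) and one pivalate (19). Hydrogenolysis is placed last because it is neutral and leaves only toluene beside the sensitive polyphenol. The ester is removed by hydride before any phenol is free, and the silylenes by buffered fluoride. Each precursor differs from the next only in protecting groups, and none of these steps touches a stereocenter.

**Ring walk of the lower unit (19 ⇐ 16).** In 19 the O1–C2 bond of the lower unit is cut and C2 is reconnected to the oxygen that in 19 is the silylated O5. This gives 16, in which the lower unit is joined through C8.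

- The neighbouring cut, the C4–C6 bond itself, would require a Friedel–Crafts reaction at C6 against the intrinsic preference and would need blocking halogens. The ring walk lets the C–C bond be made where it forms readily.
- The forward reaction must bring a Lewis acid to O1 of the lower unit only, return C2 with retention, and be irreversible. A di-tert-butylsilyl triflate on the neighbouring C3 oxygen of the middle unit does the first and the last. A C3 pivalate on the lower unit does the second by double inversion.
- The ring-closing oxygen is carried as its benzyl ether, not as a free phenol. A free phenol would be silylated by 12 before the hindered alcohol and, being para to the interflavan carbon, could not be bridged. O5 also cannot be freed selectively beside O7 on an epicatechin-derived ring. The benzyl group is lost after closure.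
- Pivalate is preferred to acetate on the lower unit. It survives the methanolysis that frees the middle C3 hydroxyl, and its tert-butyl group shields the acyl carbon of the acyloxonium ion.

**Ring walk of the middle unit (16 ⇐ 15 ⇐ 11).** Putting an acetate back on O3 of the middle unit gives 15. Applying the same retro ring walk to the middle unit of 15 gives 11, in which both junctions are 4β→8.

- The middle unit must walk first. It needs its C3 oxygen as a participating acetate, and only afterwards can that oxygen carry the silicon for the lower unit.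
- This fixes three different C3 oxygens in 11: free hydroxyl (top), acetate (middle), pivalate (lower).
- The first silylene is kept as the protecting group of the top O3 and the middle O5. It also blocks a reverse walk of the middle unit in the key step.

**Upper junction (11 ⇐ 7 + 10).** The C4(top)–C8(middle) bond is cut to the C4-activated monomer 7 and the dimer 10. The dimer is used as the nucleophile, so no dimer ever has to be oxidized at C4. The forward reaction must select C8 of the upper unit of 10 and the β face of the cation.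

**Lower junction (10 ⇐ 9 + 5).** The C4(middle)–C8(lower) bond is cut to the acetylated electrophile 9 and the pivaloylated nucleophile 5. Both are monomers, and both selectivities (C8, 4β) are the intrinsic ones.

**Monomers (9 ⇐ 7 ⇐ 3; 5 ⇐ 3; 3 ⇐ 1 + 2).** Acetylation (8) relates 9 to 7. Benzylic oxidation at C4 in the presence of 2-ethoxyethanol (6) relates 7 to 3. Pivaloylation (4) relates 5 to 3. Fourfold O-benzylation with 2 relates 3 to (−)-epicatechin 1. One oxidation product, 7, serves as the top electrophile and, after acetylation, as the middle electrophile.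

## Roads not taken

**Alternative 1:** Ring A of the middle unit is disconnected at C6–C7 and C4a–C5. In the forward direction a cyclobutenone ring on C4 of the top unit would open thermally to a vinylketene and add to a silyloxy-substituted triple bond that carries the rest of the middle unit (Danheiser benzannulation). This would give the phenol A1, free only at the future O1.

- Merits: the substitution pattern of the new ring, and with it the 6-linkage, is fixed by construction, and the reaction class is known.
- Weak points: C2, C3 and C4 of the middle unit must be made by acyclic stereocontrol on the alkyne partner. The annulation has to build a fully substituted benzene next to a stereogenic bis-benzylic carbon at elevated temperature. A1 still lacks ring C of the middle unit and the whole pyran of the lower unit.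
- Comparison: this road is better in regiochemical certainty. The chosen plan sets against it that six of eight stereocenters come from epicatechin, that both C–C junctions use the standard coupling, and that the route is much shorter, at the price of an untested rearrangement.

**Alternative 2:** All three O1–C8a bonds are disconnected. Three secondary C2 hydroxyl groups would displace three aryl bromides under copper or palladium catalysis (for example CuI or Pd(OAc)2 with a ligand). This would close the three pyran rings in one operation and give A2.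

- Merits: each ring oxygen ends on the carbon that carried bromine, so the 6-linkages are unambiguous. C2 is not touched in the bond-forming event. Intramolecular aryl etherification to chromans is established.
- Weak points: the substrate would be an open-chain array of eight stereocenters, two of them bis-benzylic methines between 2,6-disubstituted arenes, with no ring to relay stereocontrol. Each aryl bromide is flanked on both sides. Secondary benzylic alkoxides on palladium are prone to β-hydride elimination. Three closures must all succeed.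
- Comparison: this road is as good or better in its key step, which is precedented and regiospecific. The chosen plan answers with a much shorter approach to the precursor, because the intact flavan rings of epicatechin are used.

**Alternative 3:** The C4–C4a bond of the top unit is disconnected. The ortho carbon of a ring A aryl ether would open a benzylic epoxide at C4 (epoxy-arene Friedel–Crafts cyclization). This would close ring C and leave the epoxide oxygen as the C3 hydroxyl, giving A3.

- Merits: C3 and C4 are set together as 3,4-trans by anti opening. The C4–aryl bond is already present before cyclization. The future middle ring in A3 is symmetric, so its later closure is regiochemically unambiguous and gives the 6-linked unit.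
- Weak points: A3 is only the top unit with a bare aryl group. The middle and lower pyran rings would each need their own asymmetric construction at a hindered position. An epoxide carrying two electron-rich aryl groups is prone to Meinwald rearrangement.
- Comparison: regiochemistry is secured here by symmetry and by a known reaction type, which the chosen plan cannot claim. The chosen plan has instead the brevity of a chiral-pool assembly in twelve steps.

Key step: step 9

Remark: flavan numbering (O1, C2, C3, C4, C4a, C5 to C8, C8a; ring B primed) is used within each unit and applied afresh after a ring walk. It is assumed that a C5 benzyl ether oxygen is nucleophilic enough to close onto the acyloxonium ion and to pass its benzyl group to 2,6-lutidine.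

## Route

**Step 1**
Reactants: 1 (−)-epicatechin; 2 benzyl bromide
Product: 3 5,7,3',4'-tetra-O-benzyl-(−)-epicatechin
Conditions: K2CO3, DMF, 0 °C → rt, argon
Reagents that add atoms: benzyl bromide, BrCc1ccccc1
Why: Williamson etherification; carbonate deprotonates only the four phenols, so the secondary C3 hydroxyl stays free, and no stereocenter is touched.

**Step 2**
Reactants: 3 5,7,3',4'-tetra-O-benzyl-(−)-epicatechin; 4 pivaloyl chloride
Product: 5 3-O-pivaloyl-5,7,3',4'-tetra-O-benzylepicatechin
Conditions: pyridine, DMAP, CH2Cl2, 40 °C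
Reagents that add atoms: pivaloyl chloride, CC(C)(C)C(=O)Cl
Why: DMAP-catalysed acylation of the axial secondary alcohol; the ester is the later participating group of the lower unit and resists the methanolysis of step 8.

**Step 3**
Reactants: 3 5,7,3',4'-tetra-O-benzyl-(−)-epicatechin; 6 2-ethoxyethanol
Product: 7 (2R,3R,4S)-5,7,3',4'-tetra-O-benzyl-4β-(2-ethoxyethoxy)epicatechin (3-OH free)
Conditions: DDQ, CH2Cl2, rt
Reagents that add atoms: 2-ethoxyethanol, CCOCCO
Why: DDQ benzylic oxidation by hydride abstraction from C4, the cation being stabilized by the ring A oxygens; the alcohol should add trans to the axial C3 hydroxyl and so set the 4β configuration.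

**Step 4**
Reactants: 7 4β-(2-ethoxyethoxy) tetra-O-benzylepicatechin; 8 acetic anhydride
Product: 9 3-O-acetyl-5,7,3',4'-tetra-O-benzyl-4β-(2-ethoxyethoxy)epicatechin
Conditions: pyridine, DMAP (cat.), rt
Reagents that add atoms: acetic anhydride, CC(=O)OC(C)=O
Why: standard acetylation of the secondary alcohol; the acetate directs the coupling of step 5 and is the participating group for the ring walk of step 7.

**Step 5**
Reactants: 9 3-O-acetyl-4β-(2-ethoxyethoxy) electrophile; 5 3-O-pivaloyl tetra-O-benzylepicatechin (in excess)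
Product: 10 dimer [3-O-acetyl-5,7,3',4'-tetra-O-benzylepicatechin]-(4β→8)-[3-O-pivaloyl-5,7,3',4'-tetra-O-benzylepicatechin]
Conditions: Me3SiOTf (cat.), CH2Cl2, −78 °C; Et3N quench
Reagents that add atoms: none
Why: Lewis-acid-promoted Friedel–Crafts flavanylation through the C4 cation; 5 should react at C8, its less hindered ring A position, and attack anti to the C3 acetoxy group should set the new C4 stereocenter as 4β (3,4-trans). The excess of 5 suppresses self-condensation of 9.

**Step 6**
Reactants: 7 4β-(2-ethoxyethoxy) tetra-O-benzylepicatechin; 10 dimer (in excess)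
Product: 11 trimer [5,7,3',4'-tetra-O-benzylepicatechin]-(4β→8)-[3-O-acetyl-5,7,3',4'-tetra-O-benzylepicatechin]-(4β→8)-[3-O-pivaloyl-5,7,3',4'-tetra-O-benzylepicatechin], top 3-OH free
Conditions: Me3SiOTf (cat.), CH2Cl2, −78 → −40 °C; aq. NaHCO3, then brief dilute HCl/THF wash
Reagents that add atoms: none
Why: the same Friedel–Crafts flavanylation; C8 of the upper unit of 10 is its most nucleophilic free position, and attack anti to the axial C3 oxygen of the cation should give the 4β bond. The acidic wash removes any trimethylsilyl ether formed on the free hydroxyl.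

**Step 7**
Reactants: 11 all-4β→8 trimer; 12 di-tert-butylsilyl bis(trifluoromethanesulfonate)
Product: 15 ring-walked trimer [5,7,3',4'-tetra-O-benzylepicatechin]-(4β→6)-[3-O-acetyl-7,3',4'-tri-O-benzylepicatechin]-(4β→8)-[3-O-pivaloyl-5,7,3',4'-tetra-O-benzylepicatechin] bearing a di-tert-butylsilylene from O3 of the top unit to O5 of the middle unit, via top silyl triflate 13 (not isolated), via acetoxonium triflate 14 (not isolated)
Conditions: 2,6-lutidine, ClCH2CH2Cl, 0 → 50 °C
Reagents that add atoms: di-tert-butylsilyl bis(trifluoromethanesulfonate), CC(C)(C)[Si](OS(=O)(=O)C(F)(F)F)(OS(=O)(=O)C(F)(F)F)C(C)(C)C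
Why: Proposed new method: 12 should silylate the only free hydroxyl (top C3–OH), and the tethered silyl triflate 13 can bind O1 of the middle unit in a seven-membered chelate, so that the O1–C2 bond ionizes with rear-side help of the C3 acetate to the acetoxonium ion 14; its benzylic C2 is then attacked 6-exo-tet by the C5 benzyl ether oxygen, the benzyl group passing to 2,6-lutidine, which moves the pyran oxygen from C8a to C5 and turns the interflavan carbon from C8 into C6. C2 is re-formed with net retention by double inversion under control of C3, and the released oxygen is held in the silylene, so the walk cannot run back. The closest known reactions are acyloxonium-mediated 1,2-trans glycosylation, debenzylative cycloetherification of benzyl ethers onto cationic carbon, and the Wessely–Moser re-closure of a pyrone ring onto the other ortho oxygen.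

**Step 8**
Reactants: 15 ring-walked trimer with middle 3-O-acetate
Product: 16 mono-silylene trimer having the middle 3-OH free (lower 3-O-pivalate kept)
Conditions: K2CO3 (cat.), MeOH–THF, 0 °C → rt
Reagents that add atoms: none
Why: base-catalysed transesterification (Zemplén-type); a secondary acetate is methanolysed far faster than a pivalate, and the silylene is shielded by its two tert-butyl groups.

**Step 9**
Reactants: 16 trimer with 6-linked middle unit, 8-linked lower unit, middle 3-OH free, lower 3-O-pivalate; 12 di-tert-butylsilyl bis(trifluoromethanesulfonate)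
Product: 19 bis-silylene trimer [5,7,3',4'-tetra-O-benzylepicatechin]-(4β→6)-[7,3',4'-tri-O-benzylepicatechin]-(4β→6)-[3-O-pivaloyl-7,3',4'-tri-O-benzylepicatechin] bearing one di-tert-butylsilylene from top O3 to middle O5 plus one from middle O3 to lower O5, via middle silyl triflate 17 (not isolated), via pivaloxonium triflate 18 (not isolated)
Conditions: 2,6-lutidine, ClCH2CH2Cl, 0 → 50 °C
Reagents that add atoms: di-tert-butylsilyl bis(trifluoromethanesulfonate), CC(C)(C)[Si](OS(=O)(=O)C(F)(F)F)(OS(=O)(=O)C(F)(F)F)C(C)(C)C
Why: Proposed new method: 12 should silylate the only free hydroxyl of 16, the hindered C3–OH of the middle unit, to give the silyl triflate 17, whose silicon is tethered through O3, C3 and C4 of the middle unit to C8 of the lower unit. Rotation about the C4–C8 bond lets it bind O1 of the lower unit in a seven-membered chelate; O-silylation makes O1 an aryloxysilane leaving group on C2, a 3,4-dialkoxybenzylic carbon, and the C3 pivalate, anti-periplanar to O1–C2 in the half-chair that has ring B axial, displaces it from the rear to give the cis-disubstituted 2-tert-butyl-1,3-dioxolan-2-ylium ion 18, the released oxygen being already locked in the seven-membered silylene ring. The C5 benzyl ether oxygen, the only other heteroatom on a carbon flanking C4a, then opens 18 at the benzylic C2 in a 6-exo-tet closure of the new ring C, and SN2 transfer of its benzyl group from the oxonium ion to 2,6-lutidine makes the closure irreversible. The closest known reactions are 1,2-trans glycosylation through acyloxonium ions, debenzylative cycloetherification of benzyl ethers onto cationic carbon, dealkylative iodocyclization of aryl methyl ethers, and the Wessely–Moser re-closure of a pyrone ring onto the other ortho oxygen. The one new stereocenter, C2, is re-formed with net retention (2R, aryl cis to the C3 oxygen) by two inversions, the first controlled by the C3 stereocenter through the acyloxonium ion, and the tert-butyl group keeps nucleophiles off the acyl carbon. Site selectivity is needed among three ether oxygens within reach of silicon: O7 of the lower unit also forms a seven-membered chelate but leads only to a primary benzyl carbon, and O1 of the middle unit is reached only through a strained five-membered chelate and has no acyl neighbour, so the fast, assisted ionization at the lower C2 should drain the equilibrating chelates. A walk back of the middle unit is excluded because its O5 is tied into the first silylene, and a walk back of the lower unit because its old O1 is tied into the second. The interflavan carbon of the lower unit thereby becomes C6.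

**Step 10**
Reactants: 19 bis-silylene trimer with lower 3-O-pivalate
Product: 20 bis-silylene trimer having the lower 3-OH free
Conditions: iBu2AlH, CH2Cl2, −78 → 0 °C; aq. potassium sodium tartrate
Reagents that add atoms: none
Why: reductive cleavage of the hindered ester by hydride; benzyl ethers and the hindered silylenes should be inert at low temperature, and no phenol is yet free.

**Step 11**
Reactants: 20 bis-silylene trimer
Product: 21 deca-O-benzyl epicatechin-(4β→6)-epicatechin-(4β→6)-epicatechin (all three 3-OH free, 5-OH free on the middle unit, 5-OH free on the lower unit)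
Conditions: HF·pyridine, pyridine, THF, 0 °C → rt
Reagents that add atoms: none
Why: fluoride-mediated cleavage of both silylenes, driven by the Si–F bond; the pyridine buffer keeps the medium away from strong acid (interflavan bonds) and from phenoxide formation.

**Step 12**
Reactants: 21 deca-O-benzyl trimer
Product: 22 epicatechin-(4β→6)-epicatechin-(4β→6)-epicatechin (CNP0163146.2)
Conditions: H2 (1 atm), Pd(OH)2/C, THF–MeOH–H2O, rt; filtration and lyophilization under argon
Reagents that add atoms: none
Why: catalytic hydrogenolysis of the ten benzyl ethers under neutral conditions, the standard last step for benzylated procyanidins; no stereocenter is touched.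

## Compound list

1 | (−)-epicatechin, (2R,3R) | Oc1cc(O)c2c(c1)O[C@H](c1ccc(O)c(O)c1)[C@H](O)C2 | starting material

2 | benzyl bromide | BrCc1ccccc1 | starting material

3 | 5,7,3',4'-tetra-O-benzyl-(−)-epicatechin, (2R,3R) | c9ccccc9COc1cc(OCc9ccccc9)c2c(c1)O[C@H](c1ccc(OCc9ccccc9)c(OCc9ccccc9)c1)[C@H](O)C2 | intermediate

4 | pivaloyl chloride | CC(C)(C)C(=O)Cl | starting material

5 | 3-O-pivaloyl-5,7,3',4'-tetra-O-benzylepicatechin, (2R,3R) | c9ccccc9COc1cc(OCc9ccccc9)c2c(c1)O[C@H](c1ccc(OCc9ccccc9)c(OCc9ccccc9)c1)[C@H](OC(=O)C(C)(C)C)C2 | intermediate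

6 | 2-ethoxyethanol | CCOCCO | starting material

7 | (2R,3R,4S)-5,7,3',4'-tetra-O-benzyl-4β-(2-ethoxyethoxy)epicatechin, 3-OH free, 3,4-trans | c9ccccc9COc1cc(OCc9ccccc9)c2c(c1)O[C@H](c1ccc(OCc9ccccc9)c(OCc9ccccc9)c1)[C@H](O)[C@H]2OCCOCC | intermediate

8 | acetic anhydride | CC(=O)OC(C)=O | starting material

9 | (2R,3R,4S)-3-O-acetyl-5,7,3',4'-tetra-O-benzyl-4β-(2-ethoxyethoxy)epicatechin | c9ccccc9COc1cc(OCc9ccccc9)c2c(c1)O[C@H](c1ccc(OCc9ccccc9)c(OCc9ccccc9)c1)[C@H](OC(C)=O)[C@H]2OCCOCC | intermediate

10 | dimer [3-O-acetyl-tetra-O-benzylepicatechin]-(4β→8)-[3-O-pivaloyl-tetra-O-benzylepicatechin], all units 2R,3R, interflavan bond 3,4-trans | c9ccccc9COc1cc(OCc9ccccc9)c2c(c1)O[C@H](c1ccc(OCc9ccccc9)c(OCc9ccccc9)c1)[C@H](OC(C)=O)[C@H]2c1c(OCc9ccccc9)cc(OCc9ccccc9)c2c1O[C@H](c1ccc(OCc9ccccc9)c(OCc9ccccc9)c1)[C@H](OC(=O)C(C)(C)C)C2 | intermediate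

11 | trimer [tetra-O-benzylepicatechin]-(4β→8)-[3-O-acetyl-tetra-O-benzylepicatechin]-(4β→8)-[3-O-pivaloyl-tetra-O-benzylepicatechin], top 3-OH free | c9ccccc9COc1cc(OCc9ccccc9)c2c(c1)O[C@H](c1ccc(OCc9ccccc9)c(OCc9ccccc9)c1)[C@H](O)[C@H]2c1c(OCc9ccccc9)cc(OCc9ccccc9)c2c1O[C@H](c1ccc(OCc9ccccc9)c(OCc9ccccc9)c1)[C@H](OC(C)=O)[C@H]2c1c(OCc9ccccc9)cc(OCc9ccccc9)c2c1O[C@H](c1ccc(OCc9ccccc9)c(OCc9ccccc9)c1)[C@H](OC(=O)C(C)(C)C)C2 | intermediate

12 | di-tert-butylsilyl bis(trifluoromethanesulfonate) | CC(C)(C)[Si](OS(=O)(=O)C(F)(F)F)(OS(=O)(=O)C(F)(F)F)C(C)(C)C | starting material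

13 | trimer 11 carrying a di-tert-butyl(trifluoromethanesulfonyloxy)silyl group on O3 of the top unit | c9ccccc9COc1cc(OCc9ccccc9)c2c(c1)O[C@H](c1ccc(OCc9ccccc9)c(OCc9ccccc9)c1)[C@H](O[Si](C(C)(C)C)(C(C)(C)C)OS(=O)(=O)C(F)(F)F)[C@H]2c1c(OCc9ccccc9)cc(OCc9ccccc9)c2c1O[C@H](c1ccc(OCc9ccccc9)c(OCc9ccccc9)c1)[C@H](OC(C)=O)[C@H]2c1c(OCc9ccccc9)cc(OCc9ccccc9)c2c1O[C@H](c1ccc(OCc9ccccc9)c(OCc9ccccc9)c1)[C@H](OC(=O)C(C)(C)C)C2 | intermediate (not isolated)

14 | ring-opened middle unit as cis-4,5-disubstituted 2-methyl-1,3-dioxolan-2-ylium triflate (C2 inverted), old O1 held in the silylene with top O3 | c9ccccc9COc1cc(OCc9ccccc9)c2c(c1)O[C@H](c1ccc(OCc9ccccc9)c(OCc9ccccc9)c1)[C@H](O[Si]3(C(C)(C)C)C(C)(C)C)[C@H]2c1c(OCc9ccccc9)cc(OCc9ccccc9)c(c1O3)[C@H](c1c(OCc9ccccc9)cc(OCc9ccccc9)c2c1O[C@H](c1ccc(OCc9ccccc9)c(OCc9ccccc9)c1)[C@H](OC(=O)C(C)(C)C)C2)[C@H]1OC(C)=[O+][C@H]1c1ccc(OCc9ccccc9)c(OCc9ccccc9)c1.[O-]S(=O)(=O)C(F)(F)F | intermediate (not isolated)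

15 | trimer [tetra-O-benzylepicatechin]-(4β→6)-[3-O-acetyl-7,3',4'-tri-O-benzylepicatechin]-(4β→8)-[3-O-pivaloyl-tetra-O-benzylepicatechin], di-tert-butylsilylene bridging top O3 and middle O5 | c9ccccc9COc1cc(OCc9ccccc9)c2c(c1)O[C@H](c1ccc(OCc9ccccc9)c(OCc9ccccc9)c1)[C@H](O[Si]3(C(C)(C)C)C(C)(C)C)[C@H]2c1c(OCc9ccccc9)cc2c(c1O3)[C@H](c1c(OCc9ccccc9)cc(OCc9ccccc9)c3c1O[C@H](c1ccc(OCc9ccccc9)c(OCc9ccccc9)c1)[C@H](OC(=O)C(C)(C)C)C3)[C@@H](OC(C)=O)[C@@H](c1ccc(OCc9ccccc9)c(OCc9ccccc9)c1)O2 | intermediate

16 | trimer 15 with the middle 3-OH free (precursor of the key step) | c9ccccc9COc1cc(OCc9ccccc9)c2c(c1)O[C@H](c1ccc(OCc9ccccc9)c(OCc9ccccc9)c1)[C@H](O[Si]3(C(C)(C)C)C(C)(C)C)[C@H]2c1c(OCc9ccccc9)cc2c(c1O3)[C@H](c1c(OCc9ccccc9)cc(OCc9ccccc9)c3c1O[C@H](c1ccc(OCc9ccccc9)c(OCc9ccccc9)c1)[C@H](OC(=O)C(C)(C)C)C3)[C@@H](O)[C@@H](c1ccc(OCc9ccccc9)c(OCc9ccccc9)c1)O2 | intermediate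

17 | trimer 16 carrying a di-tert-butyl(trifluoromethanesulfonyloxy)silyl group on O3 of the middle unit | c9ccccc9COc1cc(OCc9ccccc9)c2c(c1)O[C@H](c1ccc(OCc9ccccc9)c(OCc9ccccc9)c1)[C@H](O[Si]3(C(C)(C)C)C(C)(C)C)[C@H]2c1c(OCc9ccccc9)cc2c(c1O3)[C@H](c1c(OCc9ccccc9)cc(OCc9ccccc9)c3c1O[C@H](c1ccc(OCc9ccccc9)c(OCc9ccccc9)c1)[C@H](OC(=O)C(C)(C)C)C3)[C@@H](O[Si](C(C)(C)C)(C(C)(C)C)OS(=O)(=O)C(F)(F)F)[C@@H](c1ccc(OCc9ccccc9)c(OCc9ccccc9)c1)O2 | intermediate (not isolated)

18 | ring-opened lower unit as cis-4,5-disubstituted 2-tert-butyl-1,3-dioxolan-2-ylium triflate (C2 inverted), old O1 held in the second silylene with middle O3 | c9ccccc9COc1cc(OCc9ccccc9)c2c(c1)O[C@H](c1ccc(OCc9ccccc9)c(OCc9ccccc9)c1)[C@H](O[Si]3(C(C)(C)C)C(C)(C)C)[C@H]2c1c(OCc9ccccc9)cc2c(c1O3)[C@H](c1c(OCc9ccccc9)cc(OCc9ccccc9)c(c1O4)C[C@H]1OC(C(C)(C)C)=[O+][C@H]1c1ccc(OCc9ccccc9)c(OCc9ccccc9)c1)[C@@H](O[Si]4(C(C)(C)C)C(C)(C)C)[C@@H](c1ccc(OCc9ccccc9)c(OCc9ccccc9)c1)O2.[O-]S(=O)(=O)C(F)(F)F | intermediate (not isolated)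

19 | trimer [tetra-O-benzylepicatechin]-(4β→6)-[7,3',4'-tri-O-benzylepicatechin]-(4β→6)-[3-O-pivaloyl-7,3',4'-tri-O-benzylepicatechin], silylenes bridging top O3/middle O5 and middle O3/lower O5 (product of the key step) | c9ccccc9COc1cc(OCc9ccccc9)c2c(c1)O[C@H](c1ccc(OCc9ccccc9)c(OCc9ccccc9)c1)[C@H](O[Si]3(C(C)(C)C)C(C)(C)C)[C@H]2c1c(OCc9ccccc9)cc2c(c1O3)[C@H](c1c(OCc9ccccc9)cc3c(c1O4)C[C@@H](OC(=O)C(C)(C)C)[C@@H](c1ccc(OCc9ccccc9)c(OCc9ccccc9)c1)O3)[C@@H](O[Si]4(C(C)(C)C)C(C)(C)C)[C@@H](c1ccc(OCc9ccccc9)c(OCc9ccccc9)c1)O2 | intermediate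

20 | trimer 19 with the lower 3-OH free | c9ccccc9COc1cc(OCc9ccccc9)c2c(c1)O[C@H](c1ccc(OCc9ccccc9)c(OCc9ccccc9)c1)[C@H](O[Si]3(C(C)(C)C)C(C)(C)C)[C@H]2c1c(OCc9ccccc9)cc2c(c1O3)[C@H](c1c(OCc9ccccc9)cc3c(c1O4)C[C@@H](O)[C@@H](c1ccc(OCc9ccccc9)c(OCc9ccccc9)c1)O3)[C@@H](O[Si]4(C(C)(C)C)C(C)(C)C)[C@@H](c1ccc(OCc9ccccc9)c(OCc9ccccc9)c1)O2 | intermediate

21 | deca-O-benzyl epicatechin-(4β→6)-epicatechin-(4β→6)-epicatechin (benzyl on top O5, O7, O3', O4' and on O7, O3', O4' of the middle and lower units) | c9ccccc9COc1cc(OCc9ccccc9)c2c(c1)O[C@H](c1ccc(OCc9ccccc9)c(OCc9ccccc9)c1)[C@H](O)[C@H]2c1c(OCc9ccccc9)cc2c(c1O)[C@H](c1c(OCc9ccccc9)cc3c(c1O)C[C@@H](O)[C@@H](c1ccc(OCc9ccccc9)c(OCc9ccccc9)c1)O3)[C@@H](O)[C@@H](c1ccc(OCc9ccccc9)c(OCc9ccccc9)c1)O2 | intermediate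

22 | epicatechin-(4β→6)-epicatechin-(4β→6)-epicatechin (CNP0163146.2) | Oc1cc(O)c2c(c1)O[C@H](c1ccc(O)c(O)c1)[C@H](O)[C@H]2c1c(O)cc2c(c1O)[C@H](c1c(O)cc3c(c1O)C[C@@H](O)[C@@H](c1ccc(O)c(O)c1)O3)[C@@H](O)[C@@H](c1ccc(O)c(O)c1)O2 | target

## Step count and least certain steps

Total: 12 steps. Longest linear sequence: 11 steps (steps 1, 3, 4, 5, 6, 7, 8, 9, 10, 11, 12).

**Step 9 (key step).** Several processes could divert it:

- loss of stereocontrol at C2, if the acyloxonium ion opens to a free benzylic cation that closes from either face;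
- closure of the benzyl ether oxygen onto C3 instead of C2 of the acyloxonium ion (5-exo), which ring size favours although benzylic activation does not;
- misdirection of the silicon to O7 of the lower unit, with slow debenzylation to an unreactive silylene;
- scrambling of the acid-labile interflavan bonds by traces of triflic acid;
- failure of the silicon to reach O1, because rotation about the C4–C8 bond is hindered next to the first silylene.

Fallback (known chemistry): the lower junction is made directly at C6 by Friedel–Crafts flavanylation of a lower unit whose C8 is blocked by bromine, an established way of steering such couplings. It sets out from 5 and 9.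

- N-Bromosuccinimide (CH2Cl2, −78 °C → rt) should brominate 5 at C8 to 8-bromo-3-O-pivaloyl-5,7,3',4'-tetra-O-benzylepicatechin F1.
- The same reagent should brominate 9 at C8 to the capped electrophile 8-bromo-3-O-acetyl-4β-(2-ethoxyethoxy)-5,7,3',4'-tetra-O-benzylepicatechin F2, which can no longer condense with itself at C8.
- Coupling of F2 with an excess of F1 (Me3SiOTf, CH2Cl2, −78 → −20 °C) can then occur only at C6 and should give the capped dimer [8-bromo-3-O-acetyl-tetra-O-benzylepicatechin]-(4β→6)-[8-bromo-3-O-pivaloyl-tetra-O-benzylepicatechin] F3.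

A fallback for an untested reaction should not lean on that reaction, so the top unit is then attached in the same capped way through F4, F5 and F6 (next paragraph). The sequence comes back to the route at 22.

**Step 7.** The walking unit here carries an aryl group on C4. The reactive half-chair (ring B axial, C3 acetate equatorial) then pushes that aryl group against the peri benzyloxy group. Ionization may therefore be slow, and elimination at C2–C3 or ionization of the top unit's own ring C through a five-membered chelate may compete.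

Fallback (known chemistry): the upper junction is also made directly at C6 of a bromine-capped partner. It sets out from 7 and uses the capped dimer F3 described above, itself made from 5 and 9.

- N-Bromosuccinimide should convert 7 into 8-bromo-5,7,3',4'-tetra-O-benzyl-4β-(2-ethoxyethoxy)epicatechin F4.
- Me3SiOTf-promoted coupling of F4 with an excess of F3, whose only free ring A position is C6 of its upper unit, should give the tribromo all-4β→6 trimer F5 (top 3-OH, middle 3-O-acetate, lower 3-O-pivalate, twelve benzyl ethers).
- iBu2AlH should remove both esters to give the triol F6.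
- Hydrogenolysis over Pd(OH)2/C with Et3N should cleave the twelve benzyl ethers and the three C–Br bonds.

The sequence comes back to the route at 22.

**Step 8.** Methoxide may attack silicon of the aryloxy silylene and open it, while the hindered acetate is methanolysed only slowly. Selectivity over the pivalate may also erode on long exposure.

Fallback: from 15, both esters are removed reductively (iBu2AlH, CH2Cl2, −78 °C), which does not endanger the silylene. This gives the diol F7 (middle and lower 3-OH free). The lower 3-OH, which has a CH2 neighbour, is then re-acylated in preference to the doubly flanked middle 3-OH with pivaloyl chloride (pyridine, DMAP, 0 °C). The sequence comes back to the route at 16.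

**Step 6.** The free-hydroxyl electrophile 7 may condense with itself at its own C8 or be diverted at its hydroxyl group (O-silylation, oligomer formation). The dimer 10 also offers two further ring A positions for branching.

Fallback: from 7, the hydroxyl is silylated (tert-butyldimethylsilyl chloride, imidazole, DMF) to 3-O-tert-butyldimethylsilyl-5,7,3',4'-tetra-O-benzyl-4β-(2-ethoxyethoxy)epicatechin F8. Coupling with 10 under the conditions of step 5 should give the 3-O-silyl trimer F9. Buffered Bu4NF (AcOH, THF) removes the silyl group in the presence of both esters. The sequence comes back to the route at 11.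

## Further compounds

F1 | step 9 | 8-bromo-3-O-pivaloyl-5,7,3',4'-tetra-O-benzylepicatechin | Brc1c(OCc9ccccc9)cc(OCc9ccccc9)c2c1O[C@H](c1ccc(OCc9ccccc9)c(OCc9ccccc9)c1)[C@H](OC(=O)C(C)(C)C)C2

F2 | step 9 | 8-bromo-3-O-acetyl-5,7,3',4'-tetra-O-benzyl-4β-(2-ethoxyethoxy)epicatechin | c9ccccc9COc1cc(OCc9ccccc9)c2c(c1Br)O[C@H](c1ccc(OCc9ccccc9)c(OCc9ccccc9)c1)[C@H](OC(C)=O)[C@H]2OCCOCC

F3 | step 9 | dimer [8-bromo-3-O-acetyl-tetra-O-benzylepicatechin]-(4β→6)-[8-bromo-3-O-pivaloyl-tetra-O-benzylepicatechin] | c9ccccc9COc1cc(OCc9ccccc9)c2c(c1Br)O[C@H](c1ccc(OCc9ccccc9)c(OCc9ccccc9)c1)[C@H](OC(C)=O)[C@H]2c1c(OCc9ccccc9)c(Br)c2c(c1OCc9ccccc9)C[C@@H](OC(=O)C(C)(C)C)[C@@H](c1ccc(OCc9ccccc9)c(OCc9ccccc9)c1)O2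

F4 | step 7 | 8-bromo-5,7,3',4'-tetra-O-benzyl-4β-(2-ethoxyethoxy)epicatechin | c9ccccc9COc1cc(OCc9ccccc9)c2c(c1Br)O[C@H](c1ccc(OCc9ccccc9)c(OCc9ccccc9)c1)[C@H](O)[C@H]2OCCOCC

F5 | step 7 | trimer [8-bromo-tetra-O-benzylepicatechin]-(4β→6)-[8-bromo-3-O-acetyl-tetra-O-benzylepicatechin]-(4β→6)-[8-bromo-3-O-pivaloyl-tetra-O-benzylepicatechin] | c9ccccc9COc1cc(OCc9ccccc9)c2c(c1Br)O[C@H](c1ccc(OCc9ccccc9)c(OCc9ccccc9)c1)[C@H](O)[C@H]2c1c(OCc9ccccc9)c(Br)c2c(c1OCc9ccccc9)[C@H](c1c(OCc9ccccc9)c(Br)c3c(c1OCc9ccccc9)C[C@@H](OC(=O)C(C)(C)C)[C@@H](c1ccc(OCc9ccccc9)c(OCc9ccccc9)c1)O3)[C@@H](OC(C)=O)[C@@H](c1ccc(OCc9ccccc9)c(OCc9ccccc9)c1)O2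

F6 | step 7 | tribromo dodeca-O-benzyl all-4β→6 trimer with the three 3-OH free | c9ccccc9COc1cc(OCc9ccccc9)c2c(c1Br)O[C@H](c1ccc(OCc9ccccc9)c(OCc9ccccc9)c1)[C@H](O)[C@H]2c1c(OCc9ccccc9)c(Br)c2c(c1OCc9ccccc9)[C@H](c1c(OCc9ccccc9)c(Br)c3c(c1OCc9ccccc9)C[C@@H](O)[C@@H](c1ccc(OCc9ccccc9)c(OCc9ccccc9)c1)O3)[C@@H](O)[C@@H](c1ccc(OCc9ccccc9)c(OCc9ccccc9)c1)O2

F7 | step 8 | trimer 15 with both the middle and the lower 3-OH free (silylene retained) | c9ccccc9COc1cc(OCc9ccccc9)c2c(c1)O[C@H](c1ccc(OCc9ccccc9)c(OCc9ccccc9)c1)[C@H](O[Si]3(C(C)(C)C)C(C)(C)C)[C@H]2c1c(OCc9ccccc9)cc2c(c1O3)[C@H](c1c(OCc9ccccc9)cc(OCc9ccccc9)c3c1O[C@H](c1ccc(OCc9ccccc9)c(OCc9ccccc9)c1)[C@H](O)C3)[C@@H](O)[C@@H](c1ccc(OCc9ccccc9)c(OCc9ccccc9)c1)O2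

F8 | step 6 | 3-O-tert-butyldimethylsilyl-5,7,3',4'-tetra-O-benzyl-4β-(2-ethoxyethoxy)epicatechin | c9ccccc9COc1cc(OCc9ccccc9)c2c(c1)O[C@H](c1ccc(OCc9ccccc9)c(OCc9ccccc9)c1)[C@H](O[Si](C)(C)C(C)(C)C)[C@H]2OCCOCC

F9 | step 6 | trimer 11 with the top 3-OH as its tert-butyldimethylsilyl ether | c9ccccc9COc1cc(OCc9ccccc9)c2c(c1)O[C@H](c1ccc(OCc9ccccc9)c(OCc9ccccc9)c1)[C@H](O[Si](C)(C)C(C)(C)C)[C@H]2c1c(OCc9ccccc9)cc(OCc9ccccc9)c2c1O[C@H](c1ccc(OCc9ccccc9)c(OCc9ccccc9)c1)[C@H](OC(C)=O)[C@H]2c1c(OCc9ccccc9)cc(OCc9ccccc9)c2c1O[C@H](c1ccc(OCc9ccccc9)c(OCc9ccccc9)c1)[C@H](OC(=O)C(C)(C)C)C2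

A1 | alternative 1 | penta-O-benzyl top unit joined at C4 to the newly formed middle ring A (triisopropylsilyl ethers at the future O5 and O7, free phenol at the future O1), open middle ring C with C3 benzyl ether and C2 acetate, lower ring as a 2,6-bis(benzyloxy)-4-(tert-butyldimethylsilyloxy)phenyl group | c9ccccc9COc1cc(OCc9ccccc9)c2c(c1)O[C@H](c1ccc(OCc9ccccc9)c(OCc9ccccc9)c1)[C@H](OCc9ccccc9)[C@H]2c1c(O[Si](C(C)C)(C(C)C)C(C)C)cc(O)c(c1O[Si](C(C)C)(C(C)C)C(C)C)[C@H](c1c(OCc9ccccc9)cc(O[Si](C)(C)C(C)(C)C)cc1OCc9ccccc9)[C@@H](OCc9ccccc9)[C@@H](OC(C)=O)c1ccc(OCc9ccccc9)c(OCc9ccccc9)c1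

A2 | alternative 2 | dodeca-O-benzyl tris(3-O-tert-butyldimethylsilyl) epicatechin-(4β→6)-epicatechin-(4β→6)-epicatechin | c9ccccc9COc1cc(OCc9ccccc9)c2c(c1)O[C@H](c1ccc(OCc9ccccc9)c(OCc9ccccc9)c1)[C@H](O[Si](C)(C)C(C)(C)C)[C@H]2c1c(OCc9ccccc9)cc2c(c1OCc9ccccc9)[C@H](c1c(OCc9ccccc9)cc3c(c1OCc9ccccc9)C[C@@H](O[Si](C)(C)C(C)(C)C)[C@@H](c1ccc(OCc9ccccc9)c(OCc9ccccc9)c1)O3)[C@@H](O[Si](C)(C)C(C)(C)C)[C@@H](c1ccc(OCc9ccccc9)c(OCc9ccccc9)c1)O2

A3 | alternative 3 | 5,7,3',4'-tetra-O-benzylepicatechin with free 3-OH carrying a 2,6-bis(benzyloxy)-4-(tert-butyldimethylsilyloxy)phenyl group at C4β | c9ccccc9COc1cc(OCc9ccccc9)c2c(c1)O[C@H](c1ccc(OCc9ccccc9)c(OCc9ccccc9)c1)[C@H](O)[C@H]2c1c(OCc9ccccc9)cc(O[Si](C)(C)C(C)(C)C)cc1OCc9ccccc9
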